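Product is what you are asked for, at one time in each flask below, where starting material is dosed at a steady rate into coupling partner and catalyst, and the earlier runs are what you have to go on.

| flask | starting material | coupling partner | free catalyst | remark | time |
|---|---|---|---|---|---|
| spring | 0.20 M (fed, over 25 min) | 0.60 M | 0.27 mM | run made earlier |  |
| summer | 0.20 M (fed, over 25 min) | 0.60 M | 2.8 mM | run made earlier |  |
| dusk | 0.20 M (fed, over 25 min) | 0.69 M | 1.3 mM | run made earlier |  |
| zeta | 0.20 M (fed, over 6.0 min) | 0.600 M | 1.3 mM |  | 25 min |
| epsilon | 0.20 M (fed, over 40 min) | 0.150 M | 0.40 mM |  | 25 min |
| eta | 0.10 M (fed, over 8.0 min) | 0.600 M | 1.3 mM |  | 25 min |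
| delta | 0.060 M (fed, over 25 min) | 2.00 M | 4.0 mM |  | 25 min |
| gamma | 0.20 M (fed, over 25 min) | 0.600 M | 1.3 mM |  | 25 min |

| run | time / min | product / % |
|---|---|---|
| spring | 6.00 | 0 |
| spring | 12.0 | 2 |
| spring | 20.0 | 11 |
| spring | 25.0 | 9 |
| summer | 3.00 | 2 |
| summer | 8.00 | 21 |
| summer | 15.0 | 40 |
| summer | 25.0 | 80 |
| dusk | 3.00 | 4 |
| dusk | 8.00 | 10 |
| dusk | 15.0 | 22 |
| dusk | 25.0 | 41 |

(readings scatter by 2 percentage points)

- the flasks by amount of product, in percent of the starting material charged, highest first, at 25 min (zeta / epsilon / eta / delta / gamma)
- the amount of product, in percent of the starting material charged of the flask you put first, at 25 min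
- the amount of product, in percent of the starting material charged of the flask you put last, at 25 min

- percentages count the whole charge, also what has not yet gone in

Two numbers in the dusk run, the closest to gamma, seem not to go together. At 8.00 min the feed had brought 32.0% of the charge and 10% was product, so 22.0% stood unconverted, and at 25.0 min that figure was 59.0%, a factor of 2.68. Yet product formed at 3.43 mM/min early and 3.80 mM/min late, a factor of 1.11, which the scatter of 2 percentage points per reading cannot separate from none.

You clear this up by dividing rate by catalyst, since a rate that ignores the stock of starting material (zero order) should follow the catalyst. From the second reading to the last, the summer run gives 2.48 /min and the dusk run 2.81 /min, so I take their mean, 2.64 /min, as a reading of the turnover frequency.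

Divide gamma's charge by that speed times its catalyst and you get 58.2 min, the clearing time: the minutes the catalyst needs, at that speed, to turn the whole charge into product. It is longer than the feed, so in gamma, and in zeta with the same charge and catalyst, I estimate about 42.9%, which is no upper limit, since the summer reading alone gives 40.3% and the dusk reading alone 45.6%, with zeta slightly ahead because its feed ends sooner. Eta's clearing time is 29.1 min, which gives an estimate near 85.9%. Epsilon's is 189 min, which gives an estimate near 13.2%. Delta's is 5.68 min, shorter than its feed, so I expect delta to follow its feed.

The forecast gives delta > eta > zeta > gamma > epsilon, with 92% (83% to 98%) first and 9% (3% to 15%) last, on the ground that “rate scales with catalyst and is almost zero order in starting material”. My order is the same, but my estimate for epsilon stands above its figure.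

The simulation gives delta > eta > zeta > gamma > epsilon, with 96.2% for delta and 11.3% for epsilon, from this scheme:

    starting material + free catalyst → catalyst intermediate A (k = 502 /M/min)
    catalyst intermediate A → catalyst intermediate B (k = 9.44 /min)
    coupling partner + catalyst intermediate B → catalyst intermediate C (k = 150 /M/min)
    catalyst intermediate C ⇌ catalyst intermediate D (K = 1.30, k = 4.70 /min)
    catalyst intermediate D → free catalyst + product (k = 644 /min)

At 25.0 min delta holds 80.5% of its catalyst free, with its clearing time of 5.68 min well inside its feed of 25 min. Charge delta's neighbour with 0.24 M of starting material instead and the clearing time becomes 22.7 min, still under the feed but close to it. That neighbour gives 90.1%, with free catalyst down to 22.8% and 8.7% of its starting material left.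

The runs are simulated with constants of no real substance, noise included.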